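The two phthalide halves are numbered separately: the hydroxylated half is C1–C7a, the other half is primed, and the links are C7–C6' and C4–C7'. The plan cuts C7–C7a and C4–C3a of the bicyclo[2.2.2]octene. The etheno bridge C3a=C7a of that bicycle holds C1 and C3, the two carbons of the unprimed lactone ring, and it points away from the carbocycle attached through C5' and C7a'. It can therefore arrive as one alkyne. A Diels–Alder addition of allyl 4-oxooct-2-ynoate to an enantiopure cis-fused 6-silyloxy diene (decalin skeleton, C7a' ketone as dioxolane) makes both bonds, both six-membered rings containing the bridge, and stereocentres C4 and C7. It also leaves C6 oxygenated. The primed lactone follows by acylation, triflation and carbonylation.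

Key step: step 9

Remark (assumption, step 5): the (S)-catalyst is taken to expose the enone face that leads to 11. This follows the accepted binding model (boron on the carbonyl oxygen, α-C–H···O contact, one face covered by a phenyl group). If a correlation showed the opposite sense, the (R)-catalyst would be used and nothing else changes.

Remark (design): the dienophile acid is carried as its allyl ester. The unprimed lactone is closed before C6 is unmasked, because a free C6 ketone next to the open C3 ketone is a non-enolisable vinylogous 1,3-diketone. Hydroxide could cleave it at C6–C7.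

Step 1
Reactants: 1 propiolic acid; 2 allyl alcohol
Product: 3 allyl propiolate
Conditions: p-toluenesulfonic acid monohydrate (cat.), cyclohexane, reflux, Dean–Stark trap
Reagents that add atoms: none
Why: Fischer esterification is driven to completion by azeotropic removal of water, the electron-poor terminal alkyne is inert to catalytic sulfonic acid, and the allyl ester is chosen because it can later be removed without acid or hydroxide.

Step 2
Reactants: 3 allyl propiolate; 4 pentanal
Product: 6 allyl 4-hydroxyoct-2-ynoate (racemic), via lithium acetylide 5 (not isolated)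
Conditions: LiN(iPr)2, THF, −78 °C; then 4, −78 °C; AcOH quench
Reagents that add atoms: none
Why: The alkyne C–H is the only acidic site, so the amide base gives acetylide 5, which is stable at −78 °C and adds 1,2 to the aldehyde (acetylide carbonyl addition); the carbinol centre forms as a racemate and disappears in step 3.

Step 3
Reactants: 6 allyl 4-hydroxyoct-2-ynoate
Product: 7 allyl 4-oxooct-2-ynoate
Conditions: Dess–Martin periodinane, CH2Cl2, 0 → 23 °C
Reagents that add atoms: none
Why: Dess–Martin oxidation converts the propargylic alcohol into the ynone under neutral, non-nucleophilic conditions, which matters because 7 is a strong Michael acceptor.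

Step 4
Reactants: 8 methyl vinyl ketone
Product: 9 2-(triisopropylsilyloxy)buta-1,3-diene
Conditions: iPr3SiOTf, Et3N, Et2O, 0 → 23 °C
Reagents that add atoms: triisopropylsilyl triflate, CC(C)[Si](C(C)C)(C(C)C)OS(=O)(=O)C(F)(F)F
Why: Soft enolisation of the methyl ketone by the silyl triflate/amine pair with O-silylation (silyl enol ether formation) gives the 2-silyloxydiene, since the vinyl side has no enolisable hydrogen.

Step 5
Reactants: 10 cyclohex-2-en-1-one; 9 2-(triisopropylsilyloxy)buta-1,3-diene
Product: 11 (4aR,8aS)-6-(triisopropylsilyloxy)-3,4,4a,5,8,8a-hexahydronaphthalen-1(2H)-one (cis-fused; C1 = C7a', C4a = C6', C8a = C7', C6 = C6)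
Conditions: (S)-3,3-diphenyl-1-(o-tolyl)tetrahydro-1H,3H-pyrrolo[1,2-c][1,3,2]oxazaborole (20 mol%), HNTf2 (17 mol%), CH2Cl2, −20 °C
Reagents that add atoms: none
Why: This is an enantioselective Diels–Alder reaction under protonated-oxazaborolidine catalysis, a documented pairing of cyclic enones with 2-(trialkylsilyloxy)dienes: suprafacial addition to the ring alkene fixes the cis relation of C6'–H and C7'–H, the donor places C7 on the enone β-carbon C6' ("para" rule), the bound catalyst leaves only one enone face open, and the bulky silyl group resists transfer to triflimide, which would open an achiral background channel.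

Step 6
Reactants: 11 silyl enol ether ketone
Product: 12 (4aR,8aR)-3,4,4a,8a-tetrahydronaphthalene-1,6(2H,5H)-dione (cis-fused enedione)
Conditions: Pd(OAc)2 (1.1 equiv), MeCN, 23–40 °C; rapid filtration, used at once
Reagents that add atoms: none
Why: Saegusa–Ito oxidation is regiospecific, since the palladium enolate sits on C5 and only C4 offers a β-hydrogen, and it runs without added acid or base, which protects the labile C7'–H of the γ-acyl enone.

Step 7
Reactants: 12 cis-enedione
Product: 13 (4aR,8aR)-5,5-(ethylenedioxy)-4a,5,6,7,8,8a-hexahydronaphthalen-2(1H)-one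
Conditions: Me3SiOCH2CH2OSiMe3, Me3SiOTf (5 mol%), CH2Cl2, −78 → −40 °C; pyridine quench
Reagents that add atoms: 1,2-bis(trimethylsilyloxy)ethane, C[Si](C)(C)OCCO[Si](C)(C)C
Why: Aprotic ketalisation catalysed by silyl triflate converts the isolated C7a' ketone much faster than the conjugated C6 ketone and, being cold and free of protic acid, does not enolise C7', so the cis fusion is kept and C7' is afterwards no longer α to a carbonyl group.

Step 8
Reactants: 13 ketal enone
Product: 15 (4aS,8aR)-2-(tert-butyldimethylsilyloxy)-5,5-(ethylenedioxy)-4a,5,6,7,8,8a-hexahydronaphthalene, via lithium dienolate 14 (not isolated)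
Conditions: LiN(iPr)2, THF, −78 °C; then tBuMe2SiOTf, −78 °C; Et3N-buffered work-up
Reagents that add atoms: tert-butyldimethylsilyl triflate, CC(C)(C)[Si](C)(C)OS(=O)(=O)C(F)(F)F
Why: Kinetic deprotonation of the enone at the α' position C7 gives the cross-conjugated dienolate 14, which the silyl triflate traps on oxygen at −78 °C before it can equilibrate to the extended dienolate through C7' (kinetic silyl dienol ether formation); no stereocentre is touched.

Step 9
Reactants: 15 cis-fused 6-silyloxy diene; 7 allyl 4-oxooct-2-ynoate
Product: 16 bicyclo[2.2.2]octadiene keto ester (4R,7S,6'R,7'R): C7a–CO2allyl, C3a–C(O)C4H9, C5=C6–OSiMe2tBu, C7a' dioxolane, C5' and C7a' syn to the C5=C6 bridge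
Conditions: toluene (1 M), 2,6-di-tert-butyl-4-methylphenol (trace), 23 → 60 °C
Reagents that add atoms: none
Why: This is a concerted but asynchronous normal-electron-demand [4+2] cycloaddition; the closest known reaction type is the Diels–Alder addition of acetylenic esters and ketones to 2-silyloxycyclohexa-1,3-dienes, which gives bicyclo[2.2.2]octadienes. C7–C7a and C4–C3a form suprafacially on both partners, so the alkyne bridges the 1,4-positions of the existing cyclohexadiene and closes, in one cycloaddition event, the two six-membered rings that contain the new bridge (C7–C7a–C3a–C4–C5–C6 and C7–C7a–C3a–C4–C7'–C6'). The new stereocentres C7 (S) and C4 (R) are both controlled by the resident centres C6' and C7': the alkyne can only reach the diene face that bears the two ring-fusion hydrogens, the other face being covered by C5', C7a' and the dioxolane, and this puts the etheno bridge anti to that carbocycle as in 27. The selectivity that has to be won is regiochemical and is secured electronically: the silyloxy donor on C6 makes C7 the most nucleophilic diene terminus, the ketone outweighs the ester as acceptor and makes the ester-bearing alkyne carbon the most electrophilic one, and these two atoms bond ahead of the others. A linear dienophile poses no endo/exo question, and a bath temperature of at most 60 °C stays well below the range in which such adducts lose the C6'–C7' bridge as an alkene and aromatise (Alder–Rickert cleavage). The enol ether left at C5=C6 fixes the oxygen on C6 and keeps that carbonyl group masked until the keto ester has been closed to the lactone.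

Step 10
Reactants: 16 cycloadduct
Product: 18 (Z)-butylidene lactone silyl enol ether (4R,7S,6'R,7'R), via keto acid 17 (not isolated)
Conditions: Pd(PPh3)4 (5 mol%), morpholine, THF, 0 → 23 °C; then Ac2O, Et3N, 4-(dimethylamino)pyridine (cat.), 0 → 23 °C; then DBU
Reagents that add atoms: none
Why: Zerovalent palladium ionises the allyl ester and morpholine takes up the allyl group (Tsuji–Trost deallylation), after which γ-keto acid 17 loses acetic acid through the acetate of its hydroxylactone form (dehydrative enol lactonisation) to give the Z-butylidene lactone, Z being preferred because the E isomer would press the propyl chain against C4–H, and enol ether and dioxolane survive because no hydroxide or acid is present.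

Step 11
Reactants: 18 lactone silyl enol ether
Product: 19 C6 ketone (4R,7S,6'S,7'R)
Conditions: HF·pyridine, pyridine, THF, 0 °C
Reagents that add atoms: none
Why: Buffered hydrogen fluoride cleaves the Si–O bond and C5 is protonated (protodesilylation of a silyl enol ether), leaving dioxolane and enol lactone intact, and with C3 locked in the lactone the freed ketone no longer belongs to a vinylogous 1,3-diketone, so it cannot fragment by retro-Claisen cleavage.

Step 12
Reactants: 19 C6 ketone
Product: 20 C6 alcohol (4R,6R,7S,6'R,7'R), hydroxyl group pointing towards the C6'–C7' bridge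
Conditions: NaBH4, CeCl3·7H2O, MeOH/THF (1:1), −78 °C
Reagents that add atoms: none
Why: Luche reduction is fast and strictly 1,2 at the isolated bicyclic ketone and spares the dienyl lactone at −78 °C, and hydride arrives from the side of the flat etheno-lactone bridge because the opposite side of C6 is blocked by C5'H2, which sets (6R).

Step 13
Reactants: 20 C6 alcohol
Product: 21 C6 tert-butyldimethylsilyl ether
Conditions: tBuMe2SiOTf, 2,6-lutidine, CH2Cl2, 0 → 23 °C
Reagents that add atoms: tert-butyldimethylsilyl triflate, CC(C)(C)[Si](C)(C)OS(=O)(=O)C(F)(F)F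
Why: The crowded secondary alcohol needs the silyl triflate and a hindered pyridine base (O-silylation), and the ether keeps this oxygen out of the acylation, sulfonylation and acylpalladium chemistry that follows.

Step 14
Reactants: 21 silyl ether ketal
Product: 22 C7a' ketone (4R,6R,7S,6'R,7'R)
Conditions: pyridinium p-toluenesulfonate (20 mol%), acetone/H2O (9:1), 55 °C
Reagents that add atoms: water, O
Why: Mild acid-catalysed acetal hydrolysis frees the ketone while the hindered silyl ether and the enol lactone tolerate the pyridinium salt, and C7' cannot invert because a trans fusion on an edge of the bicyclo[2.2.2]octene would demand a torsion of about 120° inside a six-membered ring.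

Step 15
Reactants: 22 C7a' ketone; 23 pentanoyl chloride
Product: 24 3a'-pentanoyl ketone, drawn as its chelated enol (C7a'–OH, C7a'=C3a')
Conditions: MgBr2·OEt2, iPr2NEt, CH2Cl2, 0 → 23 °C; dilute HCl work-up
Reagents that add atoms: none
Why: Soft enolisation with MgBr2·OEt2 and a tertiary amine followed by C-acylation (Claisen-type acylation of a ketone to a 1,3-diketone) needs no strong base, so the butylidene lactone is not deprotonated, and the reaction occurs at the C3a' methylene because acylation at C7' would build a quaternary centre next to the cage.

Step 16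
Reactants: 24 enolised 1,3-diketone
Product: 25 C7a' enol triflate (C7a'=C3a', pentanoyl on C3a')
Conditions: Tf2O, iPr2NEt, CH2Cl2, −78 °C
Reagents that add atoms: triflic anhydride, O=S(=O)(OS(=O)(=O)C(F)(F)F)C(F)(F)F
Why: O-Sulfonylation of the enolised diketone (enol triflate formation) is expected on the ring oxygen, since 2-acylcyclohexanones enolise with the double bond inside the ring and the alternative exocyclic tetrasubstituted enol triflate suffers allylic strain with C4'H2.

Step 17
Reactants: 25 enol triflate
Product: 26 bis[(Z)-butylidene lactone] C6 silyl ether (4R,6R,7S,6'S,7'R)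
Conditions: PdCl2(PPh3)2 (5 mol%), CO (5 bar), Et3N, MeCN, 60 °C
Reagents that add atoms: carbon monoxide, [C-]#[O+]
Why: In this carbonylative lactonisation, oxidative addition of the vinyl triflate to zerovalent palladium, CO insertion and capture of the acylpalladium unit by the enol oxygen of the adjacent pentanoyl group (known for β-halo enones and 2-haloaryl ketones) close the five-membered ring, and the Z-alkene results because the E isomer would clash with C4'H2.

Step 18
Reactants: 26 silyl ether
Product: 27 target CNP0289078.2 (4R,6R,7S,6'S,7'R; both butylidene groups Z)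
Conditions: HF·pyridine, THF, 0 → 23 °C
Reagents that add atoms: none
Why: Fluoride-driven cleavage of the silyl ether under weakly acidic conditions leaves both base-sensitive enol lactones and all stereocentres untouched.

Compound list
1 | propiolic acid | C#CC(=O)O | starting material
2 | allyl alcohol | C=CCO | starting material
3 | allyl propiolate | C#CC(=O)OCC=C | intermediate
4 | pentanal | CCCCC=O | starting material
5 | lithium acetylide of 3 (not isolated) | [Li]C#CC(=O)OCC=C | intermediate
6 | allyl 4-hydroxyoct-2-ynoate (racemic) | CCCCC(O)C#CC(=O)OCC=C | intermediate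
7 | allyl 4-oxooct-2-ynoate | CCCCC(=O)C#CC(=O)OCC=C | intermediate
8 | methyl vinyl ketone | CC(=O)C=C | starting material
9 | 2-(triisopropylsilyloxy)buta-1,3-diene | C=CC(=C)O[Si](C(C)C)(C(C)C)C(C)C | intermediate
10 | cyclohex-2-en-1-one | O=C1C=CCCC1 | starting material
11 | (4aR,8aS)-6-(triisopropylsilyloxy)-3,4,4a,5,8,8a-hexahydronaphthalen-1(2H)-one, cis-fused | O=C2CCC[C@@H]3CC(O[Si](C(C)C)(C(C)C)C(C)C)=CC[C@H]23 | intermediate
12 | (4aR,8aR)-3,4,4a,8a-tetrahydronaphthalene-1,6(2H,5H)-dione, cis-fused | O=C2CCC[C@@H]3CC(=O)C=C[C@H]23 | intermediate
13 | (4aR,8aR)-5,5-(ethylenedioxy)-4a,5,6,7,8,8a-hexahydronaphthalen-2(1H)-one | C1COC2(O1)CCC[C@@H]3CC(=O)C=C[C@H]23 | intermediate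
14 | lithium cross-conjugated dienolate of 13 (not isolated) | C1COC2(O1)CCC[C@@H]3C=C(O[Li])C=C[C@H]23 | intermediate
15 | (4aS,8aR)-2-(tert-butyldimethylsilyloxy)-5,5-(ethylenedioxy)-4a,5,6,7,8,8a-hexahydronaphthalene (C7=C6(OSi)–C5=C4 diene, cis-fused) | C1COC2(O1)CCC[C@@H]3C=C(O[Si](C)(C)C(C)(C)C)C=C[C@H]23 | intermediate
16 | key cycloadduct, (4R,7S,6'R,7'R)-bicyclo[2.2.2]octadiene allyl keto ester with C5=C6 silyl enol ether and C7a' dioxolane | C1COC2(O1)CCC[C@@H]3[C@H]4C(C(=O)OCC=C)=C(C(=O)CCCC)[C@H](C=C4O[Si](C)(C)C(C)(C)C)[C@H]23 | intermediate
17 | keto acid from 16, in equilibrium with its hydroxylactone (not isolated) | C1COC2(O1)CCC[C@@H]3[C@H]4C(C(=O)O)=C(C(=O)CCCC)[C@H](C=C4O[Si](C)(C)C(C)(C)C)[C@H]23 | intermediate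
18 | (Z)-butylidene lactone with C5=C6 silyl enol ether and C7a' dioxolane | C1COC2(O1)CCC[C@@H]3[C@H]4C5=C(/C(=C/CCC)OC5=O)[C@H](C=C4O[Si](C)(C)C(C)(C)C)[C@H]23 | intermediate
19 | C6 ketone, lactone, C7a' dioxolane | C1COC2(O1)CCC[C@@H]3[C@H]4C5=C(/C(=C/CCC)OC5=O)[C@H](CC4=O)[C@H]23 | intermediate
20 | (6R)-alcohol, OH syn to the C6'–C7' bridge | C1COC2(O1)CCC[C@@H]3[C@H]4C5=C(/C(=C/CCC)OC5=O)[C@H](C[C@H]4O)[C@H]23 | intermediate
21 | C6 tert-butyldimethylsilyl ether of 20 | C1COC2(O1)CCC[C@@H]3[C@H]4C5=C(/C(=C/CCC)OC5=O)[C@H](C[C@H]4O[Si](C)(C)C(C)(C)C)[C@H]23 | intermediate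
22 | C7a' ketone | O=C2CCC[C@@H]3[C@H]4C5=C(/C(=C/CCC)OC5=O)[C@H](C[C@H]4O[Si](C)(C)C(C)(C)C)[C@H]23 | intermediate
23 | pentanoyl chloride | CCCCC(=O)Cl | starting material
24 | 3a'-pentanoyl ketone as chelated enol | OC2=C(C(=O)CCCC)CC[C@@H]3[C@H]4C5=C(/C(=C/CCC)OC5=O)[C@H](C[C@H]4O[Si](C)(C)C(C)(C)C)[C@H]23 | intermediate
25 | C7a' enol triflate | FC(F)(F)S(=O)(=O)OC2=C(C(=O)CCCC)CC[C@@H]3[C@H]4C5=C(/C(=C/CCC)OC5=O)[C@H](C[C@H]4O[Si](C)(C)C(C)(C)C)[C@H]23 | intermediate
26 | bis[(Z)-butylidene lactone] C6 silyl ether | CCC/C=C1\OC(=O)C2=C1CC[C@@H]1[C@H]3C4=C(/C(=C/CCC)OC4=O)[C@H](C[C@H]3O[Si](C)(C)C(C)(C)C)[C@H]21 | intermediate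
27 | CNP0289078.2, (4R,6R,7S,6'S,7'R) | CCC/C=C1\OC(=O)C2=C1CC[C@@H]1[C@H]3C4=C(/C(=C/CCC)OC4=O)[C@H](C[C@H]3O)[C@H]21 | target

Total step count: 18. Longest linear sequence: 15 steps (steps 4–18, from methyl vinyl ketone). Steps 1–3 form the short branch.

Steps most likely to fail

Step 9. The ester may compete with the ketone in steering the alkyne, so that part of the material adds with the reversed orientation. A slow reaction at the hindered C4 terminus could also tempt to temperatures at which cycloreversion with aromatisation begins. The fallback sets out from 15 and uses a dienophile with a single acceptor. Commercial hept-1-yn-3-ol is brominated at the alkyne terminus (N-bromosuccinimide, AgNO3 cat., acetone) to 1-bromohept-1-yn-3-ol F1. This is oxidised with Dess–Martin periodinane to 1-bromohept-1-yn-3-one F2. Its cycloaddition to 15 gives the β-bromo enone cycloadduct F3 (Br on C7a, pentanoyl on C3a). Carbonylative lactonisation of F3 (PdCl2(PPh3)2, CO, Et3N, MeCN) then installs C1 and closes the ring. The route is rejoined at 18.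

Step 17. Ring closure by the weakly nucleophilic enol oxygen may be slower than reduction or adventitious hydrolysis of the acylpalladium intermediate. The fallback sets out from 25 and separates carbon–carbon bond formation from ring closure. Hydroxycarbonylation of the vinyl triflate (Pd(OAc)2, PPh3, KOAc, CO 1 bar, DMF, aqueous work-up) gives the primed keto acid F4. This is closed as in the second half of step 10 (Ac2O, Et3N, 4-(dimethylamino)pyridine, then DBU). The route is rejoined at 26.

Step 6. The product is a γ-acyl enone. Enolisation towards C7' during the oxidation or on handling would erode the cis ring fusion or shift the double bond. The fallback sets out from 11 and reverses the order of events, so that this compound is never formed. The C7a' ketone of 11 is ketalised first (Me3SiOCH2CH2OSiMe3, Me3SiOTf cat., CH2Cl2, −78 °C) to the ketal silyl enol ether F5. Only then is Saegusa–Ito oxidation with Pd(OAc)2 carried out. The route is rejoined at 13.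

Further compounds
F1 | step 9 | 1-bromohept-1-yn-3-ol (racemic) | CCCCC(O)C#CBr
F2 | step 9 | 1-bromohept-1-yn-3-one | CCCCC(=O)C#CBr
F3 | step 9 | β-bromo enone cycloadduct (Br on C7a, pentanoyl on C3a, C5=C6 silyl enol ether, C7a' dioxolane) | C1COC2(O1)CCC[C@@H]3[C@H]4C(Br)=C(C(=O)CCCC)[C@H](C=C4O[Si](C)(C)C(C)(C)C)[C@H]23
F4 | step 17 | primed keto acid (C7a'–CO2H, C3a'–pentanoyl), in equilibrium with its hydroxylactone | OC(=O)C2=C(C(=O)CCCC)CC[C@@H]3[C@H]4C5=C(/C(=C/CCC)OC5=O)[C@H](C[C@H]4O[Si](C)(C)C(C)(C)C)[C@H]23
F5 | step 6 | ketal silyl enol ether (C7a' dioxolane, C5=C6–OSi(iPr)3, cis-fused) | C1COC2(O1)CCC[C@@H]3CC(O[Si](C(C)C)(C(C)C)C(C)C)=CC[C@H]23
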